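## Retrosynthetic overview

1. The enal is made last, by Heck arylation of acrolein diethyl acetal with a 6-bromo-1,4-benzodioxane. The acid quench of that step also removes the phenol MOM group.
2. The CH2OH group at C2 of the dioxane comes from a vinyl group (ozonolysis, then NaBH4).
3. The dioxane is the only ring formed. It is closed by aryl C–O coupling of a syn β-aryloxy alcohol onto an ortho C–I bond, with retention, so syn becomes trans.
4. The key C2–C3 bond joins the aldehyde carbon of MOM-syringaldehyde to the oxygen-bearing carbon of an aryloxyallene. That carbon is a masked acrolein C1 and natively electrophilic. Ipc2BH hydroboration makes it nucleophilic as a chiral Z-γ-aryloxyallylborane, and both stereocentres are set in this step.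
5. The aryloxyallene comes from 4-bromo-2-iodophenol and propargyl bromide (O-alkylation, then isomerisation).

Assumption: crystalline (+)-Ipc2BH, made beforehand from (−)-α-pinene and BH3·SMe2, is treated as a stock reagent and its preparation is not counted as a step.

## Route

Step 1
Reactants: 1 syringaldehyde (4-hydroxy-3,5-dimethoxybenzaldehyde)
Product: 2 3,5-dimethoxy-4-(methoxymethoxy)benzaldehyde
Conditions: MOMCl (1.2 equiv), K2CO3, acetone, 0 °C to rt
Reagents that add atoms: chloromethyl methyl ether (MOMCl), COCCl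
Why: Williamson-type O-alkylation of the acidic para-formyl phenol gives a MOM acetal that survives borane, peroxide, carbonate bases, ozone and borohydride and leaves in the final acid quench.

Step 2
Reactants: 3 4-bromo-2-iodophenol; 4 propargyl bromide
Product: 5 4-bromo-2-iodo-1-(prop-2-yn-1-yloxy)benzene
Conditions: K2CO3, DMF, rt
Reagents that add atoms: none
Why: Williamson ether synthesis (SN2 of the phenoxide on the primary propargylic bromide), in which neither aryl halide reacts.

Step 3
Reactants: 5 4-bromo-2-iodo-1-(prop-2-yn-1-yloxy)benzene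
Product: 6 4-bromo-2-iodo-1-(propa-1,2-dien-1-yloxy)benzene (aryloxyallene)
Conditions: KOtBu (0.3 equiv), THF, 0 °C to rt
Reagents that add atoms: none
Why: Base-catalysed propargyl–allenyl prototropic isomerisation, which stops at the oxygen-conjugated allene with catalytic base at or below room temperature.

Step 4
Reactants: 6 4-bromo-2-iodo-1-(propa-1,2-dien-1-yloxy)benzene; 2 3,5-dimethoxy-4-(methoxymethoxy)benzaldehyde
Product: 9 (1S,2S)-2-(4-bromo-2-iodophenoxy)-1-[3,5-dimethoxy-4-(methoxymethoxy)phenyl]but-3-en-1-ol (syn), via Z-aryloxyallylborane 7 (not isolated), via borinate adduct 8 (not isolated)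
Conditions: 6 (1.15 equiv), (+)-Ipc2BH (1.1 equiv), toluene, −25 °C, 5 h; 2 (1.0 equiv), −78 to −40 °C, 12 h; 3 M NaOH, 30% H2O2, 0 °C to rt
Reagents that add atoms: none
Why: Proposed new method: the bulky dialkylborane should add to the terminal C=C of the allene from the side away from the aryloxy group (B to CH2, H to the central carbon), giving under kinetic control the Z-γ-aryloxyallylborane 7, in which the oxygen-bearing carbon (natively an acceptor, the C1 of acrolein) is now the donor terminus; this attacks the Re face of aldehyde 2 through a closed Zimmerman–Traxler chair, so the Z geometry gives the syn relationship and the isopinocampheyl groups from (−)-α-pinene give the (1S,2S) enantiomer, the closest known reaction types being Brown alkoxyallylboration with Z-γ-alkoxyallyl-B(Ipc)2 reagents (made there by lithiation, which these aryl halides would not survive) and kinetic Ipc2BH hydroboration of boryl-, stannyl- and silylallenes followed by aldehyde allylboration.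

Step 5
Reactants: 9 (1S,2S)-2-(4-bromo-2-iodophenoxy)-1-[3,5-dimethoxy-4-(methoxymethoxy)phenyl]but-3-en-1-ol
Product: 10 (2S,3S)-6-bromo-3-[3,5-dimethoxy-4-(methoxymethoxy)phenyl]-2-ethenyl-2,3-dihydro-1,4-benzodioxine (trans)
Conditions: CuI (10 mol%), 3,4,7,8-tetramethyl-1,10-phenanthroline (20 mol%), Cs2CO3 (1.5 equiv), toluene, 80 °C, Ar
Reagents that add atoms: none
Why: Intramolecular Ullmann-type C–O coupling in which the copper alkoxide engages the far more reactive ortho C–I bond (six-membered ring, C–Br untouched at 80 °C) and the carbinol C–O bond is never broken, so both centres are retained and syn gives trans-(2S,3S); palladium is avoided because it would cyclise onto the vinyl group or ionise the allylic aryl ether.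

Step 6
Reactants: 10 (2S,3S)-6-bromo-3-[3,5-dimethoxy-4-(methoxymethoxy)phenyl]-2-ethenyl-2,3-dihydro-1,4-benzodioxine
Product: 12 [(2S,3S)-6-bromo-3-[3,5-dimethoxy-4-(methoxymethoxy)phenyl]-2,3-dihydro-1,4-benzodioxin-2-yl]methanol, via aldehyde 11 (not isolated)
Conditions: O3, CH2Cl2/MeOH, −78 °C (Sudan Red 7B end point); NaBH4, −78 to 0 °C
Reagents that add atoms: ozone, [O-][O+]=O
Why: Ozonolysis with reductive work-up (Criegee mechanism), in which the terminal alkene outruns the arenes when ozone is stopped at the dye end point and immediate cold borohydride reduction prevents epimerisation or β-elimination of α-aryloxy aldehyde 11, so C2 keeps its configuration.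

Step 7
Reactants: 12 [(2S,3S)-6-bromo-3-[3,5-dimethoxy-4-(methoxymethoxy)phenyl]-2,3-dihydro-1,4-benzodioxin-2-yl]methanol; 13 acrolein diethyl acetal (3,3-diethoxyprop-1-ene)
Product: 16 (2E)-3-[(2S,3S)-3-(4-hydroxy-3,5-dimethoxyphenyl)-2-(hydroxymethyl)-2,3-dihydro-1,4-benzodioxin-6-yl]prop-2-enal, via Heck acetal 14 (not isolated), via MOM-protected enal 15 (not isolated)
Conditions: Pd(OAc)2 (3 mol%), nBu4NOAc, K2CO3, KCl, DMF, 90 °C; then 3 M HCl, THF, 40 °C
Reagents that add atoms: water, O
Why: Mizoroki–Heck arylation of acrolein diethyl acetal under ligand-free ammonium acetate conditions gives the E-cinnamaldehyde acetal, and the aqueous acid quench hydrolyses first the acetal and then the hindered aryl MOM ether without touching the stereocentres (trans is also the thermodynamic isomer).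

## Compound list

1 | syringaldehyde | COc1cc(C=O)cc(OC)c1O | starting material
2 | 3,5-dimethoxy-4-(methoxymethoxy)benzaldehyde | COCOc1c(OC)cc(C=O)cc1OC | intermediate
3 | 4-bromo-2-iodophenol | Oc1ccc(Br)cc1I | starting material
4 | propargyl bromide | C#CCBr | starting material
5 | 4-bromo-2-iodo-1-(prop-2-yn-1-yloxy)benzene | C#CCOc1ccc(Br)cc1I | intermediate
6 | 4-bromo-2-iodo-1-(propa-1,2-dien-1-yloxy)benzene | C=C=COc1ccc(Br)cc1I | intermediate
7 | [(2Z)-3-(4-bromo-2-iodophenoxy)prop-2-en-1-yl]diisopinocampheylborane, Ipc groups from (−)-α-pinene | Brc1ccc(O/C=C\CB([C@H]2C[C@H]3C[C@@H]([C@@H]2C)C3(C)C)[C@H]2C[C@H]3C[C@@H]([C@@H]2C)C3(C)C)c(I)c1 | intermediate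
8 | diisopinocampheylborinate ester of 9 | COCOc1c(OC)cc(cc1OC)[C@H](OB([C@H]2C[C@H]3C[C@@H]([C@@H]2C)C3(C)C)[C@H]2C[C@H]3C[C@@H]([C@@H]2C)C3(C)C)[C@H](C=C)Oc1ccc(Br)cc1I | intermediate
9 | (1S,2S)-2-(4-bromo-2-iodophenoxy)-1-[3,5-dimethoxy-4-(methoxymethoxy)phenyl]but-3-en-1-ol | COCOc1c(OC)cc(cc1OC)[C@H](O)[C@H](C=C)Oc1ccc(Br)cc1I | intermediate
10 | (2S,3S)-6-bromo-3-[3,5-dimethoxy-4-(methoxymethoxy)phenyl]-2-ethenyl-2,3-dihydro-1,4-benzodioxine | COCOc1c(OC)cc(cc1OC)[C@@H]1Oc2cc(Br)ccc2O[C@H]1C=C | intermediate
11 | (2R,3S)-6-bromo-3-[3,5-dimethoxy-4-(methoxymethoxy)phenyl]-2,3-dihydro-1,4-benzodioxine-2-carbaldehyde (same spatial arrangement, descriptor changes by priority) | COCOc1c(OC)cc(cc1OC)[C@@H]1Oc2cc(Br)ccc2O[C@H]1C=O | intermediate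
12 | [(2S,3S)-6-bromo-3-[3,5-dimethoxy-4-(methoxymethoxy)phenyl]-2,3-dihydro-1,4-benzodioxin-2-yl]methanol | COCOc1c(OC)cc(cc1OC)[C@@H]1Oc2cc(Br)ccc2O[C@H]1CO | intermediate
13 | acrolein diethyl acetal | C=CC(OCC)OCC | starting material
14 | [(2S,3S)-6-[(1E)-3,3-diethoxyprop-1-en-1-yl]-3-[3,5-dimethoxy-4-(methoxymethoxy)phenyl]-2,3-dihydro-1,4-benzodioxin-2-yl]methanol | COCOc1c(OC)cc(cc1OC)[C@@H]1Oc2cc(/C=C/C(OCC)OCC)ccc2O[C@H]1CO | intermediate
15 | (2E)-3-[(2S,3S)-3-[3,5-dimethoxy-4-(methoxymethoxy)phenyl]-2-(hydroxymethyl)-2,3-dihydro-1,4-benzodioxin-6-yl]prop-2-enal | COCOc1c(OC)cc(cc1OC)[C@@H]1Oc2cc(/C=C/C=O)ccc2O[C@H]1CO | intermediate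
16 | (2E)-3-[(2S,3S)-3-(4-hydroxy-3,5-dimethoxyphenyl)-2-(hydroxymethyl)-2,3-dihydro-1,4-benzodioxin-6-yl]prop-2-enal | COc1cc([C@@H]2Oc3cc(/C=C/C=O)ccc3O[C@H]2CO)cc(OC)c1O | target

## Step count and risks

Total step count: 7.
Longest linear sequence: 6 steps (3 → 5 → 6 → 9 → 10 → 12 → 16).

**Step 4 is the most exposed step.**
- Boron may go to the central allene carbon, after which aryloxide is lost.
- The Z-allylborane may drift to E by a 1,3-borotropic shift.
- The ee may stop near 90%. In that case crystalline 10 or 12 is recrystallised to enantiopurity.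

The fallback sets out from 6 and comes back at 9. It separates reagent formation from the asymmetric addition. Hydroboration of 6 with pinacolborane, catalysed by Pt(dba)2 and tris(2,4,6-trimethoxyphenyl)phosphine, gives the isolable and configurationally stable (Z)-2-[3-(4-bromo-2-iodophenoxy)prop-2-en-1-yl]-4,4,5,5-tetramethyl-1,3,2-dioxaborolane F1, whose geometry can be checked and purified. Allylboration of 2 with F1 is then catalysed by the chiral phosphoric acid (R)-TRIP (5 mol%, toluene, −30 °C), which directs Re-face attack. This gives the pinacol borate ester of 9 F2, which is hydrolysed on work-up to 9.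

**Step 5 is the second risk.**
- The heated carbonate medium may let the alkoxide displace the allylic aryloxide, giving an epoxide.
- The coupling may simply stall on the hindered benzylic alkoxide.

The fallback sets out from 9 and comes back at 10. It reverses the role of the arene. Treatment with i-PrMgCl·LiCl (2.1 equiv, −20 °C) first deprotonates the alcohol and then exchanges only the iodide. Quenching with B(OMe)3 and aqueous NH4Cl gives {5-bromo-2-[(1S,2S)-1-hydroxy-1-[3,5-dimethoxy-4-(methoxymethoxy)phenyl]but-3-en-2-yl]oxyphenyl}boronic acid F3. This is closed at room temperature by an oxidative intramolecular Chan–Lam etherification (Cu(OAc)2, DMAP, 4 Å sieves, O2, CH2Cl2). No strong base or heating is used, and both centres are again retained.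

**Step 7 is the third risk.**
- The electron-rich bromide may insert slowly.
- β-Hydride elimination toward the acetal carbon would give the saturated ester instead of the enal.

The fallback sets out from 12 and comes back at 14. It brings in the three-carbon unit as a preformed β-formylvinyl donor. Suzuki–Miyaura coupling of 12 with commercial (E)-2-(3,3-diethoxyprop-1-en-1-yl)-4,4,5,5-tetramethyl-1,3,2-dioxaborolane (PdCl2(dppf), K2CO3, dioxane/water, 80 °C) fixes both the regiochemistry and the E geometry. The same acid treatment then carries 14 through 15 to 16. This fallback makes no compound outside the list (F0).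

## Further compounds

F1 | step 4 | (Z)-2-[3-(4-bromo-2-iodophenoxy)prop-2-en-1-yl]-4,4,5,5-tetramethyl-1,3,2-dioxaborolane | Brc1ccc(O/C=C\CB2OC(C)(C)C(C)(C)O2)c(I)c1
F2 | step 4 | pinacol borate ester of 9 | COCOc1c(OC)cc(cc1OC)[C@H](OB2OC(C)(C)C(C)(C)O2)[C@H](C=C)Oc1ccc(Br)cc1I
F3 | step 5 | {5-bromo-2-[(1S,2S)-1-hydroxy-1-[3,5-dimethoxy-4-(methoxymethoxy)phenyl]but-3-en-2-yl]oxyphenyl}boronic acid | COCOc1c(OC)cc(cc1OC)[C@H](O)[C@H](C=C)Oc1ccc(Br)cc1B(O)O
F0 | step 7 | none | none
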